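**Retrosynthetic overview**
1. Target 26 ⇐ singlet-oxygen ene reaction on the 4(5)-Z-ene furanone 24, which moves the alkene to C4(15) and installs C5–OH; no ring is formed.
2. Furanone 24 ⇐ transannular ketalisation/elimination of the C10 hydroxyl onto C3 of a macrocyclic 10-hydroxy-1,3-dione equivalent (3-methoxy enone 22); this is the last ring formed.
3. Ten-membered carbocycle and α-methylene-γ-lactone ⇐ one CrCl2 Barbier macrocyclisation of open-chain 18 that forges C6–C7 (the bond the germacrene cyclase makes) and sets C6 and C7.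
4. Open chain 18 ⇐ butenolide by ring-closing metathesis; C1–C2 by acetylide opening of lactone 11 (C10 from a copper/bis(oxazoline) pyruvate aldol, C8 from Noyori transfer hydrogenation) with commercial (Z)-enynol 1.
5. Ring order: butenolide (allyl donor) → carbocycle plus α-methylene lactone (one step) → 3(2H)-furanone.

Assumption: germacrane numbering is used (C1 ketone, C3–O–C10 furanone bridge, C6 angelate, 12,8-lactone); the target is the (5S,6S,7R,8S,10R) isomer given by the SMILES.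

**Step 1**
Reactants: 1 (Z)-3-methylpent-2-en-4-yn-1-ol
Product: 2 (Z)-triethyl[(3-methylpent-2-en-4-yn-1-yl)oxy]silane
Conditions: TESCl, imidazole, CH2Cl2, 0 °C
Reagents that add atoms: chlorotriethylsilane, CC[Si](Cl)(CC)CC
Why: Standard silylation of the primary alcohol; the Z alkene (C3 and C6 cis, as needed for ring closure) is untouched.

**Step 2**
Reactants: 3 pent-3-yn-2-one
Product: 4 trimethyl(pent-1-en-3-yn-2-yloxy)silane
Conditions: TMSOTf, Et3N, CH2Cl2, 0 °C
Reagents that add atoms: trimethylsilyl triflate, C[Si](C)(C)OS(=O)(=O)C(F)(F)F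
Why: Soft enolisation/silylation of the only enolisable methyl gives the enol silane for the Mukaiyama aldol.

**Step 3**
Reactants: 4 trimethyl(pent-1-en-3-yn-2-yloxy)silane; 5 methyl pyruvate
Product: 7 methyl (2R)-2-hydroxy-2-methyl-4-oxohept-5-ynoate, via trimethylsilyl ether 6 (not isolated)
Conditions: Cu(OTf)2 (10 mol %), (R,R)-t-Bu-box (11 mol %), THF, −78 °C; then 1 M HCl
Reagents that add atoms: none
Why: Evans-type catalytic enantioselective Mukaiyama aldol to pyruvate; the pyruvate chelated to the square-planar divalent copper bis(oxazoline) complex is attacked on its re face with the (R,R)-ligand (mirror image of the (S,S)/si-face/(S) case), which sets C10 as R.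

**Step 4**
Reactants: 7 methyl (2R)-2-hydroxy-2-methyl-4-oxohept-5-ynoate
Product: 8 methyl (2R)-2-methyl-4-oxo-2-[(triethylsilyl)oxy]hept-5-ynoate
Conditions: TESOTf, 2,6-lutidine, CH2Cl2, −78 → 0 °C
Reagents that add atoms: triethylsilyl triflate, CC[Si](CC)(CC)OS(=O)(=O)C(F)(F)F
Why: Silylation of the tertiary carbinol blocks retro-aldol and keeps the C10 oxygen masked until the late furanone closure.

**Step 5**
Reactants: 8 methyl (2R)-2-methyl-4-oxo-2-[(triethylsilyl)oxy]hept-5-ynoate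
Product: 10 (3R,5S)-3-methyl-5-(prop-1-yn-1-yl)-3-[(triethylsilyl)oxy]oxolan-2-one, via hydroxy ester 9 (not isolated)
Conditions: Ru(p-cymene)[(S,S)-TsNCHPhCHPhNH] (1 mol %), i-PrOH, 25 °C; then PPTS (cat.), PhMe, 60 °C
Reagents that add atoms: none
Why: Noyori asymmetric transfer hydrogenation of an alkynyl ketone is reagent-controlled (alkynyl takes the aryl position, so the (S,S)-catalyst gives the (S)-propargylic alcohol, C8), and acid-catalysed lactonisation ties O8 to C1.

**Step 6**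
Reactants: 10 (3R,5S)-3-methyl-5-(prop-1-yn-1-yl)-3-[(triethylsilyl)oxy]oxolan-2-one
Product: 11 (3R,5S)-3-methyl-5-[(1Z)-prop-1-en-1-yl]-3-[(triethylsilyl)oxy]oxolan-2-one
Conditions: H2 (1 atm), Pd/CaCO3 poisoned with Pb(OAc)2, quinoline, EtOAc, 25 °C
Reagents that add atoms: none
Why: Lindlar semihydrogenation gives the Z-propenyl group that later serves as the metathesis partner; no stereocentre is touched.

**Step 7**
Reactants: 2 (Z)-triethyl[(3-methylpent-2-en-4-yn-1-yl)oxy]silane; 11 (3R,5S)-3-methyl-5-[(1Z)-prop-1-en-1-yl]-3-[(triethylsilyl)oxy]oxolan-2-one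
Product: 14 (2Z,4S,6R,8E,10Z)-4-hydroxy-9-methoxy-6,10-dimethyl-6,12-bis[(triethylsilyl)oxy]dodeca-2,8,10-trien-7-one, via lithium acetylide 12 (not isolated), via hydroxy ynone 13 (not isolated)
Conditions: n-BuLi, THF, −78 °C; add 11, −78 → −40 °C; AcOH, −78 °C; then MeOH, PBu3 (10 mol %), 0 → 25 °C
Reagents that add atoms: methanol, CO
Why: Single acetylide addition to the lactone (stable lactolate) forms C1–C2 and frees the C8 hydroxyl; phosphine-catalysed conjugate addition of methanol to C3 then turns the ynone into a vinylogous ester (the methyl enol ether of the 1,3-dione), removing the alkyne before metathesis; the C2=C3 geometry is inconsequential.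

**Step 8**
Reactants: 14 the C8 alcohol; 15 2-(bromomethyl)acrylic acid
Product: 16 the C8 2-(bromomethyl)acrylate ester of 14
Conditions: DIC, DMAP (5 mol %), CH2Cl2, −20 → 0 °C
Reagents that add atoms: none
Why: Steglich esterification of the only free hydroxyl, with retention at C8.

**Step 9**
Reactants: 16 the C8 2-(bromomethyl)acrylate ester
Product: 17 (5S)-3-(bromomethyl)-5-[(2R,4E,6Z)-5-methoxy-2,6-dimethyl-3-oxo-2,8-bis(triethylsilyloxy)octa-4,6-dien-1-yl]furan-2(5H)-one
Conditions: second-generation Hoveyda–Grubbs catalyst (10 mol %), PhMe, 80 °C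
Reagents that add atoms: none
Why: Ring-closing metathesis between the Z-propenyl group and the acrylate gives the 3-(bromomethyl)butenolide (propene lost); the trisubstituted push-pull diene is inert to the ruthenium carbene.

**Step 10**
Reactants: 17 the bromomethyl butenolide
Product: 18 (2Z,4E,7R)-8-[(2S)-4-(bromomethyl)-5-oxo-2,5-dihydrofuran-2-yl]-4-methoxy-3,7-dimethyl-6-oxo-7-[(triethylsilyl)oxy]octa-2,4-dienal
Conditions: (COCl)2, DMSO, CH2Cl2, −78 → −40 °C; then Et3N, −78 → 0 °C
Reagents that add atoms: none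
Why: Swern conditions cleave and oxidise a primary triethylsilyl ether directly to the aldehyde while the hindered tertiary silyl ether survives; low temperature preserves the Z-enal.

**Step 11**
Reactants: 18 the bromo aldehyde
Product: 19 (4Z)-6α-hydroxy-3-methoxy-1-oxo-10α-[(triethylsilyl)oxy]germacra-2,4,11(13)-trien-12,8α-olide (H-7α, H-8β, 10β-CH3)
Conditions: CrCl2 (10 equiv), THF (0.002 M, slow addition), 25 °C; aq. work-up
Reagents that add atoms: none
Why: Nozaki–Hiyama-type Barbier macrocyclisation in which the allylchromium from the bromomethylbutenolide adds through C7 to the aldehyde, closing the ten-membered ring at C6–C7 and unveiling the α-methylene lactone; attack anti to the C8 side chain gives the trans-lactone (C7), and a chair transition state with the enal residue equatorial gives the anti 6α-alcohol (C6).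

**Step 12**
Reactants: 19 the macrocyclic alcohol; 20 angelic acid ((Z)-2-methylbut-2-enoic acid)
Product: 22 (4Z)-6α-angeloyloxy-3-methoxy-1-oxo-10α-[(triethylsilyl)oxy]germacra-2,4,11(13)-trien-12,8α-olide, via mixed anhydride 21 (not isolated)
Conditions: 20, 2,4,6-trichlorobenzoyl chloride, Et3N, PhMe, 25 °C; then 19, 60 °C (no DMAP)
Reagents that add atoms: none
Why: Yamaguchi esterification without a nucleophilic catalyst acylates the C6 hydroxyl with retention and avoids angelate-to-tiglate isomerisation; it also removes O6 as a competitor for C3 in the next step.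

**Step 13**
Reactants: 22 the macrocyclic angelate
Product: 24 (4Z)-6α-angeloyloxy-3,10α-epoxy-1-oxogermacra-2,4,11(13)-trien-12,8α-olide, via tertiary alcohol 23 (not isolated)
Conditions: 48 % aq. HF/MeCN (1:19), 0 → 25 °C
Reagents that add atoms: none
Why: Desilylation frees the C10 hydroxyl, which adds across the ring to C3 of the vinylogous ester and expels methanol (acid-catalysed cyclodehydration of an α′-hydroxy-1,3-dione equivalent to a 3(2H)-furanone); C10 reacts through oxygen, so its configuration is retained.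

**Step 14**
Reactants: 24 the 4(5)-ene furanone
Product: 26 target, 5β-hydroxy-6α-angeloyloxy-3,10α-epoxy-1-oxogermacra-2,4(15),11(13)-trien-12,8α-olide, via hydroperoxide 25 (not isolated)
Conditions: O2, tetraphenylporphyrin (cat.), visible light, CH2Cl2, −20 °C; then PPh3
Reagents that add atoms: oxygen, O=O
Why: Schenck ene reaction: singlet oxygen bonds to C5 and abstracts a C15 hydrogen (the alkyl group geminal to the conjugating furanone), giving the exocyclic alkene; with H-6 eclipsing the alkene (minimised A1,3 strain against C3) the exposed face is the one bearing O6, which gives 5S, and PPh3 reduces the hydroperoxide.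

**Compound list**
1 | (Z)-3-methylpent-2-en-4-yn-1-ol | C#C/C(C)=C\CO | starting material
2 | (Z)-triethyl[(3-methylpent-2-en-4-yn-1-yl)oxy]silane | C#C/C(C)=C\CO[Si](CC)(CC)CC | intermediate
3 | pent-3-yn-2-one | CC#CC(C)=O | starting material
4 | trimethyl(pent-1-en-3-yn-2-yloxy)silane | CC#CC(=C)O[Si](C)(C)C | intermediate
5 | methyl pyruvate | CC(=O)C(=O)OC | starting material
6 | methyl (2R)-2-methyl-4-oxo-2-[(trimethylsilyl)oxy]hept-5-ynoate | CC#CC(=O)C[C@@](C)(O[Si](C)(C)C)C(=O)OC | intermediate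
7 | methyl (2R)-2-hydroxy-2-methyl-4-oxohept-5-ynoate | CC#CC(=O)C[C@@](C)(O)C(=O)OC | intermediate
8 | methyl (2R)-2-methyl-4-oxo-2-[(triethylsilyl)oxy]hept-5-ynoate | CC#CC(=O)C[C@@](C)(O[Si](CC)(CC)CC)C(=O)OC | intermediate
9 | methyl (2R,4S)-4-hydroxy-2-methyl-2-[(triethylsilyl)oxy]hept-5-ynoate | CC#C[C@@H](O)C[C@@](C)(O[Si](CC)(CC)CC)C(=O)OC | intermediate
10 | (3R,5S)-3-methyl-5-(prop-1-yn-1-yl)-3-[(triethylsilyl)oxy]oxolan-2-one | CC#C[C@@H]1C[C@@](C)(O[Si](CC)(CC)CC)C(=O)O1 | intermediate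
11 | (3R,5S)-3-methyl-5-[(1Z)-prop-1-en-1-yl]-3-[(triethylsilyl)oxy]oxolan-2-one | C/C=C\[C@@H]1C[C@@](C)(O[Si](CC)(CC)CC)C(=O)O1 | intermediate
12 | lithium acetylide of 2 | [Li]C#C/C(C)=C\CO[Si](CC)(CC)CC | intermediate
13 | (2Z,4S,6R,10Z)-4-hydroxy-6,10-dimethyl-6,12-bis[(triethylsilyl)oxy]dodeca-2,10-dien-8-yn-7-one | CC[Si](CC)(CC)OC/C=C(C)\C#CC(=O)[C@](C)(O[Si](CC)(CC)CC)C[C@H](O)/C=C\C | intermediate
14 | (2Z,4S,6R,8E,10Z)-4-hydroxy-9-methoxy-6,10-dimethyl-6,12-bis[(triethylsilyl)oxy]dodeca-2,8,10-trien-7-one | CC[Si](CC)(CC)OC/C=C(C)\C(OC)=C/C(=O)[C@](C)(O[Si](CC)(CC)CC)C[C@H](O)/C=C\C | intermediate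
15 | 2-(bromomethyl)acrylic acid | C=C(CBr)C(=O)O | starting material
16 | 2-(bromomethyl)acrylate ester of 14 at the C8 oxygen | CC[Si](CC)(CC)OC/C=C(C)\C(OC)=C/C(=O)[C@](C)(O[Si](CC)(CC)CC)C[C@H](OC(=O)C(=C)CBr)/C=C\C | intermediate
17 | (5S)-3-(bromomethyl)-5-[(2R,4E,6Z)-5-methoxy-2,6-dimethyl-3-oxo-2,8-bis(triethylsilyloxy)octa-4,6-dien-1-yl]furan-2(5H)-one | CC[Si](CC)(CC)OC/C=C(C)\C(OC)=C/C(=O)[C@](C)(O[Si](CC)(CC)CC)C[C@@H]1OC(=O)C(CBr)=C1 | intermediate
18 | (2Z,4E,7R)-8-[(2S)-4-(bromomethyl)-5-oxo-2,5-dihydrofuran-2-yl]-4-methoxy-3,7-dimethyl-6-oxo-7-[(triethylsilyl)oxy]octa-2,4-dienal | O=C/C=C(C)\C(OC)=C/C(=O)[C@](C)(O[Si](CC)(CC)CC)C[C@@H]1OC(=O)C(CBr)=C1 | intermediate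
19 | (4Z)-6α-hydroxy-3-methoxy-1-oxo-10α-[(triethylsilyl)oxy]germacra-2,4,11(13)-trien-12,8α-olide | C=C1C(=O)O[C@H]2C[C@@](C)(O[Si](CC)(CC)CC)C(=O)/C=C(OC)\C(C)=C/[C@@H](O)[C@H]12 | intermediate
20 | angelic acid | C/C=C(/C)C(=O)O | starting material
21 | angelic 2,4,6-trichlorobenzoic anhydride | C/C=C(/C)C(=O)OC(=O)c1c(Cl)cc(Cl)cc1Cl | intermediate
22 | (4Z)-6α-angeloyloxy-3-methoxy-1-oxo-10α-[(triethylsilyl)oxy]germacra-2,4,11(13)-trien-12,8α-olide | C=C1C(=O)O[C@H]2C[C@@](C)(O[Si](CC)(CC)CC)C(=O)/C=C(OC)\C(C)=C/[C@@H](OC(=O)/C(C)=C\C)[C@H]12 | intermediate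
23 | (4Z)-6α-angeloyloxy-10α-hydroxy-3-methoxy-1-oxogermacra-2,4,11(13)-trien-12,8α-olide | C=C1C(=O)O[C@H]2C[C@@](C)(O)C(=O)/C=C(OC)\C(C)=C/[C@@H](OC(=O)/C(C)=C\C)[C@H]12 | intermediate
24 | (4Z)-6α-angeloyloxy-3,10α-epoxy-1-oxogermacra-2,4,11(13)-trien-12,8α-olide | C=C1C(=O)O[C@H]2C[C@@]3(C)OC(=CC3=O)/C(C)=C\[C@@H](OC(=O)/C(C)=C\C)[C@H]12 | intermediate
25 | 6α-angeloyloxy-3,10α-epoxy-5β-hydroperoxy-1-oxogermacra-2,4(15),11(13)-trien-12,8α-olide | C=C1C(=O)O[C@H]2C[C@@]3(C)OC(=CC3=O)C(=C)[C@H](OO)[C@@H](OC(=O)/C(C)=C\C)[C@H]12 | intermediate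
26 | CNP0120053.1, (5S,6S,7R,8S,10R)-6α-angeloyloxy-3,10α-epoxy-5β-hydroxy-1-oxogermacra-2,4(15),11(13)-trien-12,8α-olide | C=C1C(=O)O[C@H]2C[C@@]3(C)OC(=CC3=O)C(=C)[C@H](O)[C@@H](OC(=O)/C(C)=C\C)[C@H]12 | target

**Step count**
Total: 14 steps. Longest linear sequence: 13 steps (3 → 26, steps 2–14); step 1 is a one-step side branch.

**Three steps most likely to fail, with fallbacks**

Step 11 (Barbier macrocyclisation). The open chain may oligomerise, close on the wrong butenolide face, or suffer attack of the new C6 alkoxide on C3. The fallback reverses the order of ring formation and sets out from 18. Aqueous HF in MeCN removes the tertiary silyl ether, and the freed C10 hydroxyl closes onto C3 of the open chain with loss of methanol to give furanone enal F1. The furanone then acts as a rigid turn that holds C6 near C7, and CrCl2 cyclisation gives the bridged hydroxy furanone F2. Yamaguchi angeloylation of F2 rejoins the route at 24.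

Step 14 (singlet-oxygen ene reaction). The deactivated C4=C5 alkene may react slowly, the diene may undergo [4+2] addition, or the facial selectivity may be poor. The fallback sets out from 19 and builds the same functionality by epoxidation and isomerisation. m-CPBA, directed by the C6 hydroxyl (threo, same A1,3 conformer), epoxidises C4=C5 to give epoxy alcohol F3. Yamaguchi angeloylation gives epoxy angelate F4. Diethylaluminium 2,2,6,6-tetramethylpiperidide removes a C15 proton and opens the epoxide at C4 to give allylic alcohol F5 (5β-OH, 4(15)-ene). Aqueous HF in MeCN then removes the silyl ether and closes the furanone across the ring, rejoining the route at 26.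

Step 9 (ring-closing metathesis of the 2-substituted acrylate). Closure to a trisubstituted butenolide is slow and the allylic bromide may not survive. The fallback sets out from 14 and adds C13 after ring closure. Acryloyl chloride with i-Pr2NEt gives acrylate F6. Metathesis of this unhindered acrylate with second-generation Grubbs catalyst gives butenolide F7. Morita–Baylis–Hillman hydroxymethylation (aqueous formaldehyde, PMe3 catalyst) gives hydroxymethyl butenolide F8. CBr4/PPh3 converts F8 into 17, where the route is rejoined.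

**Further compounds**
F1 | step 11 | (2Z)-3-{(5R)-5-[((2S)-4-(bromomethyl)-5-oxo-2,5-dihydrofuran-2-yl)methyl]-5-methyl-4-oxo-4,5-dihydrofuran-2-yl}but-2-enal | O=C/C=C(C)\C1=CC(=O)[C@@](C)(C[C@@H]2OC(=O)C(CBr)=C2)O1
F2 | step 11 | (4Z)-3,10α-epoxy-6α-hydroxy-1-oxogermacra-2,4,11(13)-trien-12,8α-olide | C=C1C(=O)O[C@H]2C[C@@]3(C)OC(=CC3=O)/C(C)=C\[C@@H](O)[C@H]12
F3 | step 14 | 4,5-epoxide of 19, epoxide oxygen trans to the 6α-hydroxyl | C=C1C(=O)O[C@H]2C[C@@](C)(O[Si](CC)(CC)CC)C(=O)/C=C(OC)\[C@]3(C)O[C@@H]3[C@@H](O)[C@H]12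
F4 | step 14 | 6-O-angelate of F3 | C=C1C(=O)O[C@H]2C[C@@](C)(O[Si](CC)(CC)CC)C(=O)/C=C(OC)\[C@]3(C)O[C@@H]3[C@@H](OC(=O)/C(C)=C\C)[C@H]12
F5 | step 14 | 6α-angeloyloxy-5β-hydroxy-3-methoxy-1-oxo-10α-[(triethylsilyl)oxy]germacra-2,4(15),11(13)-trien-12,8α-olide | C=C1C(=O)O[C@H]2C[C@@](C)(O[Si](CC)(CC)CC)C(=O)/C=C(OC)\C(=C)[C@H](O)[C@@H](OC(=O)/C(C)=C\C)[C@H]12
F6 | step 9 | acrylate ester of 14 at the C8 oxygen | CC[Si](CC)(CC)OC/C=C(C)\C(OC)=C/C(=O)[C@](C)(O[Si](CC)(CC)CC)C[C@H](OC(=O)C=C)/C=C\C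
F7 | step 9 | (5S)-5-[(2R,4E,6Z)-5-methoxy-2,6-dimethyl-3-oxo-2,8-bis(triethylsilyloxy)octa-4,6-dien-1-yl]furan-2(5H)-one | CC[Si](CC)(CC)OC/C=C(C)\C(OC)=C/C(=O)[C@](C)(O[Si](CC)(CC)CC)C[C@@H]1OC(=O)C=C1
F8 | step 9 | 3-(hydroxymethyl) analogue of 17 | CC[Si](CC)(CC)OC/C=C(C)\C(OC)=C/C(=O)[C@](C)(O[Si](CC)(CC)CC)C[C@@H]1OC(=O)C(CO)=C1
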